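**Strategy.** Ring A is disconnected at its C1–C2 bond, where C1 bears the ether oxygen to ring B and C2, C4 and C6 bear hydroxyls. Unfolded there, ring A is a 6-aryloxy-3,5-dioxohexanoate whose three carbonyl carbons become C2, C4 and C6 and whose aryloxymethyl carbon becomes C1. One base-induced Claisen closure thus delivers the carbocycle, the aromatic triol and the doubly ortho-flanked diaryl ether together, the ether oxygen having been installed earlier by an unhindered Williamson alkylation. The precursor is the methyl ester of that acid carrying the undecamethylated rings B to F pentamer, which is assembled by four copper-catalysed couplings of 2,6-dimethoxyphenols with unhindered aryl bromides.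

Key step: step 15

**Remarks on the chemistry**
- Shorthand: in X–B–C–…–Y, rings B, C, D and E are 3,5-dimethoxy-1,4-phenylenedioxy units. X sits on the C1 oxygen of ring B, the C4 oxygen of each ring is bonded to C1 of the next ring, and Y sits on the C4 oxygen of the last ring written. F is 3,4,5-trimethoxyphenyl.
- Ring A, not ring B, is the ring that arises from the folded dioxohexanoate chain. Chain C6 becomes ring A C1, chain C1 becomes ring A C2, chain C3 becomes C4 and chain C5 becomes C6.
- Rings B to F are joined from ready-made 2,6-dimethoxyphenol units and are not grown by repeated ring construction. A free 2-aryloxyphloroglucinol offers no defensible way to methylate its two hindered ortho hydroxyls while sparing the unhindered para hydroxyl. In every coupling the hindrance lies on the phenoxide only.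
- The species that cyclises in step 15 is taken to be a dianion whose ester is not enolised. A trianion would hold the ester carbon as an enolate carbon and could not be attacked. The base is therefore kept between two and three equivalents. A chelating divalent counter-ion such as magnesium is avoided, because a 1,3-dicarbonyl chelate holds the two oxygens syn and the chain ends C2 and C6 apart.
- Assumption: the five starting materials named in the steps are commercially available.

**Route**

Step 1
Reactants: 1 4-(benzyloxy)-3,5-dimethoxybenzaldehyde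
Product: 3 4-(benzyloxy)-3,5-dimethoxyphenol, via aryl formate 2 (not isolated)
Conditions: mCPBA (1.3 equiv), CH2Cl2, 0 °C to rt; then K2CO3 (0.2 equiv), MeOH, rt
Reagents that add atoms: mCPBA, O=C(OO)c1cccc(Cl)c1
Why: Baeyer–Villiger oxidation of an electron-rich benzaldehyde proceeds with aryl migration to the formate, which is cleaved by base-catalysed methanolysis, as in the usual preparation of 3,4,5-trialkoxyphenols.

Step 2
Reactants: 3 4-(benzyloxy)-3,5-dimethoxyphenol
Product: 4 2-(benzyloxy)-1,3-dimethoxy-5-(methoxymethoxy)benzene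
Conditions: NaH (1.2 equiv), THF, 0 °C; MOMCl, 0 °C to rt
Reagents that add atoms: chloromethyl methyl ether (MOMCl), COCCl
Why: Williamson-type O-alkylation of the sodium phenoxide by the reactive α-chloro ether should install an acetal that is stable to base and to hydrogenolysis on the oxygen that will later carry ring A.

Step 3
Reactants: 4 2-(benzyloxy)-1,3-dimethoxy-5-(methoxymethoxy)benzene
Product: 5 2,6-dimethoxy-4-(methoxymethoxy)phenol (ring B unit)
Conditions: H2 (1 atm), 10% Pd/C, EtOAc, rt
Reagents that add atoms: none
Why: Catalytic hydrogenolysis cleaves only the benzyl C–O bond and leaves the methyl ethers and the MOM acetal intact, which unmasks the hindered C4 hydroxyl of ring B.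

Step 4
Reactants: 6 4-bromo-2,6-dimethoxyphenol
Product: 7 2-(benzyloxy)-5-bromo-1,3-dimethoxybenzene (chain-extension unit)
Conditions: BnBr, K2CO3, DMF, 60 °C
Reagents that add atoms: benzyl bromide, BrCc1ccccc1
Why: Williamson benzylation of the 2,6-dimethoxyphenoxide is routine, and the aryl bromide is inert under these conditions.

Step 5
Reactants: 5 2,6-dimethoxy-4-(methoxymethoxy)phenol; 7 2-(benzyloxy)-5-bromo-1,3-dimethoxybenzene
Product: 8 MOM–B–C–Bn, 2-(benzyloxy)-5-[2,6-dimethoxy-4-(methoxymethoxy)phenoxy]-1,3-dimethoxybenzene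
Conditions: CuI (10 mol%), picolinic acid (20 mol%), K3PO4 (2 equiv), DMSO, 100 °C, Ar
Reagents that add atoms: none
Why: Ullmann-type copper-catalysed diaryl ether synthesis should work because the bromide carbon of 7 is flanked by two ring hydrogens, so all hindrance lies on the phenoxide, which this ligand system tolerates, and benzyl, methyl and MOM ethers are inert to it.

Step 6
Reactants: 8 MOM–B–C–Bn
Product: 9 MOM–B–C–H, 4-[2,6-dimethoxy-4-(methoxymethoxy)phenoxy]-2,6-dimethoxyphenol
Conditions: H2 (1 atm), 10% Pd/C, EtOAc/MeOH, rt; product kept under Ar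
Reagents that add atoms: none
Why: Hydrogenolysis of the single benzyl ether as in step 3 should free the hindered phenol, since diaryl ethers are not cleaved under these mild conditions.

Step 7
Reactants: 9 MOM–B–C–H; 7 2-(benzyloxy)-5-bromo-1,3-dimethoxybenzene
Product: 10 MOM–B–C–D–Bn (benzyl ether of the three-ring phenol)
Conditions: CuI (10 mol%), picolinic acid (20 mol%), K3PO4 (2 equiv), DMSO, 100 °C, Ar
Reagents that add atoms: none
Why: The same Ullmann-type coupling applies, because phenol 9 has the same 4-aryloxy-2,6-dimethoxy environment as a simple syringol-type phenoxide and 7 is again the unhindered partner.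

Step 8
Reactants: 10 MOM–B–C–D–Bn
Product: 11 MOM–B–C–D–H (three-ring phenol, free OH on C4 of ring D)
Conditions: H2 (1 atm), 10% Pd/C, EtOAc/MeOH, rt; product kept under Ar
Reagents that add atoms: none
Why: Benzyl ether hydrogenolysis as in step 6, with no other reducible group present.

Step 9
Reactants: 11 MOM–B–C–D–H; 7 2-(benzyloxy)-5-bromo-1,3-dimethoxybenzene
Product: 12 MOM–B–C–D–E–Bn (benzyl ether of the four-ring phenol)
Conditions: CuI (10 mol%), picolinic acid (20 mol%), K3PO4 (2 equiv), DMSO, 100 °C, Ar
Reagents that add atoms: none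
Why: Third iteration of the Ullmann-type coupling, in which the reacting termini are electronically and sterically the same as in steps 5 and 7.

Step 10
Reactants: 12 MOM–B–C–D–E–Bn
Product: 13 MOM–B–C–D–E–H (four-ring phenol, free OH on C4 of ring E)
Conditions: H2 (1 atm), 10% Pd/C, THF/MeOH, rt; product kept under Ar
Reagents that add atoms: none
Why: Benzyl ether hydrogenolysis as in steps 6 and 8.

Step 11
Reactants: 13 MOM–B–C–D–E–H; 14 5-bromo-1,2,3-trimethoxybenzene
Product: 15 MOM–B–C–D–E–F (five-ring MOM ether)
Conditions: CuI (10 mol%), picolinic acid (20 mol%), K3PO4 (2 equiv), DMSO, 100 °C, Ar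
Reagents that add atoms: none
Why: Ullmann-type coupling of the hindered phenoxide with the unhindered ring F bromide, the same bond type as in steps 5, 7 and 9, completes the B to F chain.

Step 12
Reactants: 15 MOM–B–C–D–E–F
Product: 16 H–B–C–D–E–F (five-ring phenol, free OH on C1 of ring B)
Conditions: 3 M HCl, MeOH/THF, 50 °C
Reagents that add atoms: none
Why: Acid-catalysed acetal exchange with methanol removes the MOM group, while aryl methyl ethers and diaryl ethers are stable to dilute HCl.

Step 13
Reactants: 16 H–B–C–D–E–F; 17 methyl bromoacetate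
Product: 18 methyl 2-(five-ring aryloxy)acetate, MeO2CCH2–B–C–D–E–F
Conditions: K2CO3, acetone, reflux
Reagents that add atoms: none
Why: Williamson alkylation of the unhindered ring B phenoxide by an α-bromo ester forms the future ring A–O bond while it is still an unhindered alkyl aryl ether.

Step 14
Reactants: 18 methyl 2-(five-ring aryloxy)acetate; 19 methyl acetoacetate
Product: 21 methyl 6-(five-ring aryloxy)-3,5-dioxohexanoate, via acetoacetate dianion 20 (not isolated)
Conditions: 19 (3 equiv), NaH, THF, 0 °C; n-BuLi, 0 °C; then 18, −78 to 0 °C; aq. HCl to pH 4, 0 °C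
Reagents that add atoms: none
Why: Claisen-type acylation of the γ-carbon of the acetoacetate dianion by a methyl ester is a known route to 6-alkoxy-3,5-dioxohexanoates, the α-oxygen makes the ester more electrophilic, and the product is held as its dienolate until the cold quench.

Step 15
Reactants: 21 methyl 6-(five-ring aryloxy)-3,5-dioxohexanoate
Product: 23 2-(five-ring aryloxy)benzene-1,3,5-triol (undecamethyl ether of the target, ring A free), via cyclohexane-1,3,5-trione 22 (not isolated)
Conditions: NaH (2.5 equiv), MeOH (0.1 equiv), diglyme, 0 °C to 120 °C, Ar; then 1 M HCl, 0 °C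
Reagents that add atoms: none
Why: Two equivalents of base give the C2,C4-dianion, in which the ester is masked as its enolate; proton transfer from C6 to C2, relayed by the trace of NaOMe, gives a small equilibrium amount of the C4,C6-dianion, whose terminal carbanion adds to the now un-enolised ester carbon C1 and expels methoxide. The closest known reaction is the base-induced intramolecular Claisen (Dieckmann-type) closure of 3,5-dioxohexanoate esters to phloroglucinol, the laboratory counterpart of triketide cyclisation. Ring A closes in the 6-(enolendo)-exo-trig mode, and trione 22 tautomerises at once to the aromatic triol (held as its phenoxide), which makes the step irreversible; no stereocentre is formed. The selectivity needed is C-acylation through C6 and not O-acylation through O5 to a 4-hydroxy-2-pyranone: more than two equivalents of base leave no monoanion with a free ester for O5 to attack, fewer than three avoid the unreactive trianion, and the loosely bound sodium ion in diglyme does not lock the carbonyl oxygens into a chelate that would hold C2 and C6 apart. The aryloxy group makes C6–H more acidic than a methyl terminus would be, and no other carbon–carbonyl pairing in 21 can give a six-membered carbocycle.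

Step 16
Reactants: 23 2-(five-ring aryloxy)benzene-1,3,5-triol
Product: 24 target hexamer (CNP0187343.0)
Conditions: BBr3 (30 equiv), CH2Cl2, −78 °C to rt, Ar; then H2O, 0 °C
Reagents that add atoms: none
Why: Lewis acid-mediated cleavage of aryl methyl ethers (boron coordinates the ether oxygen and bromide attacks the methyl carbon) is the standard way to unmask polymethoxylated diaryl ethers, and the Ar–O–Ar bonds are not cleaved.

**Compound list**

1 | 4-(benzyloxy)-3,5-dimethoxybenzaldehyde | O=Cc1cc(OC)c(OCc2ccccc2)c(OC)c1 | starting material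
2 | 4-(benzyloxy)-3,5-dimethoxyphenyl formate | O=COc1cc(OC)c(OCc2ccccc2)c(OC)c1 | intermediate
3 | 4-(benzyloxy)-3,5-dimethoxyphenol | Oc1cc(OC)c(OCc2ccccc2)c(OC)c1 | intermediate
4 | 2-(benzyloxy)-1,3-dimethoxy-5-(methoxymethoxy)benzene | COCOc1cc(OC)c(OCc2ccccc2)c(OC)c1 | intermediate
5 | 2,6-dimethoxy-4-(methoxymethoxy)phenol | COCOc1cc(OC)c(O)c(OC)c1 | intermediate
6 | 4-bromo-2,6-dimethoxyphenol | COc1cc(Br)cc(OC)c1O | starting material
7 | 2-(benzyloxy)-5-bromo-1,3-dimethoxybenzene | COc1cc(Br)cc(OC)c1OCc1ccccc1 | intermediate
8 | MOM–B–C–Bn, 2-(benzyloxy)-5-[2,6-dimethoxy-4-(methoxymethoxy)phenoxy]-1,3-dimethoxybenzene | COCOc1cc(OC)c(Oc2cc(OC)c(OCc3ccccc3)c(OC)c2)c(OC)c1 | intermediate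
9 | MOM–B–C–H, 4-[2,6-dimethoxy-4-(methoxymethoxy)phenoxy]-2,6-dimethoxyphenol | COCOc1cc(OC)c(Oc2cc(OC)c(O)c(OC)c2)c(OC)c1 | intermediate
10 | MOM–B–C–D–Bn, benzyl ether of the three-ring phenol | COCOc1cc(OC)c(Oc2cc(OC)c(Oc3cc(OC)c(OCc4ccccc4)c(OC)c3)c(OC)c2)c(OC)c1 | intermediate
11 | MOM–B–C–D–H, three-ring phenol with free OH on C4 of ring D | COCOc1cc(OC)c(Oc2cc(OC)c(Oc3cc(OC)c(O)c(OC)c3)c(OC)c2)c(OC)c1 | intermediate
12 | MOM–B–C–D–E–Bn, benzyl ether of the four-ring phenol | COCOc1cc(OC)c(Oc2cc(OC)c(Oc3cc(OC)c(Oc4cc(OC)c(OCc5ccccc5)c(OC)c4)c(OC)c3)c(OC)c2)c(OC)c1 | intermediate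
13 | MOM–B–C–D–E–H, four-ring phenol with free OH on C4 of ring E | COCOc1cc(OC)c(Oc2cc(OC)c(Oc3cc(OC)c(Oc4cc(OC)c(O)c(OC)c4)c(OC)c3)c(OC)c2)c(OC)c1 | intermediate
14 | 5-bromo-1,2,3-trimethoxybenzene | COc1cc(Br)cc(OC)c1OC | starting material
15 | MOM–B–C–D–E–F, five-ring MOM ether | COCOc1cc(OC)c(Oc2cc(OC)c(Oc3cc(OC)c(Oc4cc(OC)c(Oc5cc(OC)c(OC)c(OC)c5)c(OC)c4)c(OC)c3)c(OC)c2)c(OC)c1 | intermediate
16 | H–B–C–D–E–F, five-ring phenol with free OH on C1 of ring B | Oc1cc(OC)c(Oc2cc(OC)c(Oc3cc(OC)c(Oc4cc(OC)c(Oc5cc(OC)c(OC)c(OC)c5)c(OC)c4)c(OC)c3)c(OC)c2)c(OC)c1 | intermediate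
17 | methyl bromoacetate | COC(=O)CBr | starting material
18 | methyl 2-(five-ring aryloxy)acetate, MeO2CCH2–B–C–D–E–F | COC(=O)COc1cc(OC)c(Oc2cc(OC)c(Oc3cc(OC)c(Oc4cc(OC)c(Oc5cc(OC)c(OC)c(OC)c5)c(OC)c4)c(OC)c3)c(OC)c2)c(OC)c1 | intermediate
19 | methyl acetoacetate | COC(=O)CC(C)=O | starting material
20 | methyl acetoacetate dianion (sodium lithium salt) | [Na+].[Li+].C=C([O-])C=C([O-])OC | intermediate
21 | methyl 6-(five-ring aryloxy)-3,5-dioxohexanoate (key-step precursor) | COC(=O)CC(=O)CC(=O)COc1cc(OC)c(Oc2cc(OC)c(Oc3cc(OC)c(Oc4cc(OC)c(Oc5cc(OC)c(OC)c(OC)c5)c(OC)c4)c(OC)c3)c(OC)c2)c(OC)c1 | intermediate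
22 | 2-(five-ring aryloxy)cyclohexane-1,3,5-trione | O=C1CC(=O)C(Oc2cc(OC)c(Oc3cc(OC)c(Oc4cc(OC)c(Oc5cc(OC)c(Oc6cc(OC)c(OC)c(OC)c6)c(OC)c5)c(OC)c4)c(OC)c3)c(OC)c2)C(=O)C1 | intermediate
23 | 2-(five-ring aryloxy)benzene-1,3,5-triol, undecamethyl ether of the target with ring A as free triol (key-step product) | Oc1cc(O)c(Oc2cc(OC)c(Oc3cc(OC)c(Oc4cc(OC)c(Oc5cc(OC)c(Oc6cc(OC)c(OC)c(OC)c6)c(OC)c5)c(OC)c4)c(OC)c3)c(OC)c2)c(O)c1 | intermediate
24 | CNP0187343.0: ring A 2,4,6-trihydroxyphenyl, rings B to E 3,5-dihydroxy-1,4-phenylenedioxy, ring F 3,4,5-trihydroxyphenyl, all joined by ether oxygens | Oc1cc(O)c(Oc2cc(O)c(Oc3cc(O)c(Oc4cc(O)c(Oc5cc(O)c(Oc6cc(O)c(O)c(O)c6)c(O)c5)c(O)c4)c(O)c3)c(O)c2)c(O)c1 | target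

**Totals and risks**

Total step count: 16. Longest linear sequence: 15 steps (1 to 24 through steps 1–3 and 5–16; step 4 makes the shared coupling unit 7).

Steps most likely to fail:

1. Step 15 (ring A closure). The chain may lactonise through O5, fragment by retro-Claisen cleavage at the temperature needed, or stay unchanged because the productive dianion tautomer is too thinly populated. Fallback: ring A would be attached ready-made. Phenol 16 would be coupled with commercial 2-iodo-1,3,5-trimethoxybenzene (CuI, picolinic acid, K3PO4, DMSO, 110 °C), a known Ullmann ether synthesis in which the phenoxide is unhindered and the hindrance sits on the iodide, to give the tetradecamethyl ether of the target F1. BBr3 in CH2Cl2 would then cleave all fourteen methyl ethers. The fallback sets out from 16 and comes back to the route at the target 24.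

2. Step 11 (last aryl ether coupling). Insertion of monovalent copper into the electron-rich bromide may be slow, and the electron-rich hindered phenoxide of 13 may be oxidised to a quinone, which would stall the coupling on the most advanced phenol. Fallback: the ring F aryl group would be delivered by ligand coupling at trivalent iodine, without a transition metal. Commercial 5-iodo-1,2,3-trimethoxybenzene would be oxidised with mCPBA and TsOH·H2O in MeCN and then treated with 1,3,5-trimethoxybenzene to give (3,4,5-trimethoxyphenyl)(2,4,6-trimethoxyphenyl)iodonium tosylate F2. The potassium phenoxide of 13 (KOtBu, THF, 0 to 40 °C) would be arylated by this salt, the 2,4,6-trimethoxyphenyl group staying on iodine. The fallback sets out from 13 and comes back at 15.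

3. Step 16 (global demethylation). Cleavage of eleven ethers may stop short, and the free tetradecaphenol may be lost to air oxidation during isolation. Fallback: the crude product of the BBr3 reaction on 23 would be acetylated before any purification (Ac2O, pyridine, DMAP) to the tetradecaacetate of the target F3. This compound is air-stable, soluble and separable on silica from under-demethylated material, which can be resubmitted. Acid-catalysed methanolysis under Ar (catalytic HCl in degassed MeOH, 40 °C) would then release the polyphenol. The fallback sets out from 23 and comes back at the target 24.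

**Further compounds**

F1 | step 15 | tetradecamethyl ether of the target (ring A 2,4,6-trimethoxyphenyl) | COc1cc(OC)c(Oc2cc(OC)c(Oc3cc(OC)c(Oc4cc(OC)c(Oc5cc(OC)c(Oc6cc(OC)c(OC)c(OC)c6)c(OC)c5)c(OC)c4)c(OC)c3)c(OC)c2)c(OC)c1
F2 | step 11 | (3,4,5-trimethoxyphenyl)(2,4,6-trimethoxyphenyl)iodonium tosylate | COc1cc(OC)c([I+]c2cc(OC)c(OC)c(OC)c2)c(OC)c1.Cc1ccc(cc1)S([O-])(=O)=O
F3 | step 16 | tetradecaacetate of the target | CC(=O)Oc1cc(OC(C)=O)c(Oc2cc(OC(C)=O)c(Oc3cc(OC(C)=O)c(Oc4cc(OC(C)=O)c(Oc5cc(OC(C)=O)c(Oc6cc(OC(C)=O)c(OC(C)=O)c(OC(C)=O)c6)c(OC(C)=O)c5)c(OC(C)=O)c4)c(OC(C)=O)c3)c(OC(C)=O)c2)c(OC(C)=O)c1
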